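Retrosynthetic cuts, in order: the six O–benzyl bonds; ring A is taken back from an arene to a cyclohexene carrying a 3,4-diol; the ester bond O5(ring A)–C(=O)(ring B); the ester bond O4(ring B)–C(=O)(ring C).
Enabling feature: ring A is a gallate with C3–OH and C4–OH free and only C5–O acylated. (−)-Shikimic acid has the same six-membered carbocycle (carboxyl on C1, oxygen on C3, C4 and C5), already contains the C1=C2 double bond, and sets a cis O3/O4 pair, maskable as one ketal, apart from a lone O5–H.
Forward order: rings B and C enter as finished gallate arenes and are joined first (ring C acyl onto O4 of ring B). The B–C acid is then esterified onto O5 of the masked shikimate, ring A becomes aromatic late by twofold oxidation at C3/C4 and tautomerization, and hydrogenolysis ends the route.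
Stereochemistry: the target has no stereocentre. The 3R,4S,5R centres come from the chiral pool, serve only to tell O5 from O3/O4, and are erased when ring A aromatizes.

Key step: step 11

Remark: ring A is numbered as in shikimic acid throughout (C1 bears the carboxyl carbon, O5 the acyl group). (−)-Shikimic acid, gallic acid and 3,4,5-tris(benzyloxy)benzoic acid are taken as commercial.

Step 1
Reactants: 1 (−)-shikimic acid
Product: 2 benzyl shikimate
Conditions: BnBr (1.1 equiv), Cs2CO3 (0.55 equiv), DMF, rt
Reagents that add atoms: benzyl bromide, BrCc1ccccc1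
Why: Carboxylate O-alkylation (SN2 of the caesium salt on benzyl bromide) is selective because carbonate deprotonates only the acid and not the three secondary alcohols, and C3, C4 and C5 are not touched.

Step 2
Reactants: 2 benzyl shikimate
Product: 3 benzyl 3,4-O-isopropylideneshikimate
Conditions: Me2C(OMe)2, TsOH·H2O (cat.), acetone, rt
Reagents that add atoms: 2,2-dimethoxypropane, COC(C)(C)OC
Why: Acid-catalysed transketalization puts the five-membered dioxolane on the cis O3/O4 pair only, since a dioxolane across the trans O4/O5 pair would be strained, so O5–H remains the single free hydroxyl and no stereocentre changes.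

Step 3
Reactants: 4 gallic acid
Product: 5 allyl gallate
Conditions: allyl alcohol (solvent), TsOH·H2O (cat.), 90 °C
Reagents that add atoms: allyl alcohol, C=CCO
Why: Fischer esterification in excess alcohol converts only the carboxyl group, the phenols being inert, as in the preparation of simple alkyl gallates.

Step 4
Reactants: 5 allyl gallate
Product: 6 allyl 3,4,5-tris(benzyloxy)benzoate
Conditions: BnBr (3.5 equiv), K2CO3, DMF, 60 °C, N2
Reagents that add atoms: benzyl bromide, BrCc1ccccc1
Why: Williamson ether synthesis on the three phenoxides goes to completion with excess benzyl bromide, and the allyl ester is stable to carbonate in an aprotic solvent.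

Step 5
Reactants: 6 allyl 3,4,5-tris(benzyloxy)benzoate
Product: 8 allyl 3,5-bis(benzyloxy)-4-hydroxybenzoate, via aryloxydichloroborane 7 (not isolated)
Conditions: BCl3 (1.1 equiv), C6HMe5 (3 equiv), CH2Cl2, −78 °C; then cold H2O
Reagents that add atoms: none
Why: This is the Lewis-acid cleavage of the central ether of a 1,2,3-trialkoxyarene: the O4 benzyl ether is twisted out of the ring plane (most basic oxygen), is flanked by two chelating oxygens and leaves as the phenoxide para to the ester, so about one equivalent of BCl3 at low temperature should remove this benzyl group alone while pentamethylbenzene traps the benzyl cation.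

Step 6
Reactants: 9 3,4,5-tris(benzyloxy)benzoic acid
Product: 10 3,4,5-tris(benzyloxy)benzoyl chloride
Conditions: (COCl)2 (1.5 equiv), DMF (cat.), CH2Cl2, 0 °C to rt; concentrate, use crude
Reagents that add atoms: oxalyl chloride, O=C(Cl)C(=O)Cl
Why: Acid chloride formation through the Vilsmeier-type chloroiminium catalyst is mild enough to leave aryl benzyl ethers intact, and all coproducts are gases.

Step 7
Reactants: 8 allyl 3,5-bis(benzyloxy)-4-hydroxybenzoate; 10 3,4,5-tris(benzyloxy)benzoyl chloride
Product: 11 allyl 3,5-bis(benzyloxy)-4-[3,4,5-tris(benzyloxy)benzoyloxy]benzoate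
Conditions: Et3N (1.5 equiv), DMAP (0.1 equiv), CH2Cl2, 0 °C to rt
Reagents that add atoms: none
Why: DMAP-catalysed O-acylation through the acylpyridinium ion overcomes the crowding of the doubly flanked phenol, which is the only nucleophile present.

Step 8
Reactants: 11 allyl 3,5-bis(benzyloxy)-4-[3,4,5-tris(benzyloxy)benzoyloxy]benzoate
Product: 12 3,5-bis(benzyloxy)-4-[3,4,5-tris(benzyloxy)benzoyloxy]benzoic acid
Conditions: Pd(PPh3)4 (5 mol %), p-TolSO2H (1.2 equiv), CH2Cl2, rt
Reagents that add atoms: none
Why: In this Tsuji–Trost-type deallylation zerovalent palladium ionizes the allyl ester to a π-allyl complex that the soft sulfinate captures as a sulfone, and since no amine or alkoxide is present the aryl ester between rings B and C is not attacked.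

Step 9
Reactants: 3 benzyl 3,4-O-isopropylideneshikimate; 12 3,5-bis(benzyloxy)-4-[3,4,5-tris(benzyloxy)benzoyloxy]benzoic acid
Product: 13 benzyl 5-O-{3,5-bis(benzyloxy)-4-[3,4,5-tris(benzyloxy)benzoyloxy]benzoyl}-3,4-O-isopropylideneshikimate
Conditions: EDC·HCl (1.5 equiv), DMAP (0.2 equiv), CH2Cl2, 0 °C to rt
Reagents that add atoms: none
Why: Steglich esterification joins the acid to the only free hydroxyl with retention at C5, because the C5–O bond is not broken, and a small DMAP loading at low temperature limits acyl exchange at the hindered aryl ester.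

Step 10
Reactants: 13 benzyl 5-O-{3,5-bis(benzyloxy)-4-[3,4,5-tris(benzyloxy)benzoyloxy]benzoyl}-3,4-O-isopropylideneshikimate
Product: 14 benzyl 5-O-{3,5-bis(benzyloxy)-4-[3,4,5-tris(benzyloxy)benzoyloxy]benzoyl}shikimate
Conditions: AcOH/H2O/THF (3:1:1), 55 °C
Reagents that add atoms: none
Why: Acid-catalysed ketal hydrolysis frees the cis-diol under conditions too mild for aryl esters or benzyl ethers, and the absence of base and of alcohol solvent suppresses O5-to-O4 acyl shift and transesterification.

Step 11
Reactants: 14 benzyl 5-O-{3,5-bis(benzyloxy)-4-[3,4,5-tris(benzyloxy)benzoyloxy]benzoyl}shikimate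
Product: 18 benzyl 3,4-dihydroxy-5-{3,5-bis(benzyloxy)-4-[3,4,5-tris(benzyloxy)benzoyloxy]benzoyloxy}benzoate, via bis(alkoxysulfonium) salt 15 (not isolated), via ene-3,4-dione 16 (not isolated), via cross-conjugated dienone 17 (not isolated)
Conditions: DMSO (6 equiv), (CF3CO)2O (2.5 equiv), CH2Cl2, −78 °C, then 14, 1 h; iPr2NEt (8 equiv), −78 to −20 °C, Ar; pour into cold 1 M HCl; wash with aq Na2S2O4
Reagents that add atoms: none
Why: Proposed new method: at −78 °C both hydroxyls of 14 attack dimethyl(trifluoroacetoxy)sulfonium trifluoroacetate to give the bis(alkoxysulfonium) salt 15, the amine then triggers two ylide-type eliminations of Me2S to the ene-dione 16, and enolization of C5–H toward the C4 carbonyl (dienone 17) followed by a proton shift from C6 to O3 delivers the arene, the gain in aromaticity making the cascade irreversible. The closest known reaction types are the oxidation of vicinal diols to 1,2-diones with anhydride-activated DMSO (Swern-type), the aromatization of cyclic diosphenols by enolization, and the oxidation of 3-dehydroshikimic acid to gallic acid by divalent copper salts, none of which has been shown on a shikimate carrying a carboxylate leaving group at C5. No ring is closed: the carbocycle C1–C6 is kept and becomes benzene ring A, the C1=C2 alkene supplying the first double bond and the two oxidations with their two tautomerizations the other two. No stereocentre is created, and C3, C4 and C5 are all flattened. The selectivity needed is loss of C5–H rather than loss of the C5 carboxylate (E1cB from a C3 mono-ketone through C4–H, or from 16 through C6–H); it is secured by loading O4 with the sulfonium group before any base is present, so that removal of C4–H expels Me2S, the far better leaving group, and forms C4=O, and by the expected half-chair of the ring, in which C5–H is axial and aligned with the C4 carbonyl while the C5–O bond is pseudo-equatorial and poorly aligned with the dienolate π system. Acyl shift from O5 to O4 in the catechol is held back by the cold acidic quench and should in any case be uphill, since O4 para to the ester is the more acidic phenol oxygen and hence the better leaving group.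

Step 12
Reactants: 18 benzyl 3,4-dihydroxy-5-{3,5-bis(benzyloxy)-4-[3,4,5-tris(benzyloxy)benzoyloxy]benzoyloxy}benzoate
Product: 19 3,4-dihydroxy-5-{3,5-dihydroxy-4-[(3,4,5-trihydroxybenzoyl)oxy]benzoyloxy}benzoic acid (CNP0317472.0)
Conditions: H2 (1 atm), 10% Pd/C, THF, rt; filter under Ar, concentrate below 30 °C
Reagents that add atoms: none
Why: Heterogeneous catalytic hydrogenolysis cleaves the five aryl benzyl ethers and the benzyl ester to toluene without touching aryl esters, and the neutral aprotic medium avoids the base- or alcohol-promoted para-to-meta acyl shift on ring B once its flanking phenols are free.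

Compound list
1 | (−)-shikimic acid, (3R,4S,5R)-3,4,5-trihydroxycyclohex-1-ene-1-carboxylic acid | O=C(O)C1=C[C@@H](O)[C@@H](O)[C@H](O)C1 | starting material
2 | benzyl shikimate, benzyl (3R,4S,5R)-3,4,5-trihydroxycyclohex-1-ene-1-carboxylate | O=C(OCc1ccccc1)C1=C[C@@H](O)[C@@H](O)[C@H](O)C1 | intermediate
3 | benzyl (3R,4S,5R)-3,4-O-isopropylideneshikimate (cis-fused dioxolane on O3/O4, free 5-OH trans to O4) | O=C(OCc1ccccc1)C1=C[C@H]2OC(C)(C)O[C@H]2[C@H](O)C1 | intermediate
4 | gallic acid, 3,4,5-trihydroxybenzoic acid | O=C(O)c1cc(O)c(O)c(O)c1 | starting material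
5 | allyl gallate, prop-2-enyl 3,4,5-trihydroxybenzoate | C=CCOC(=O)c1cc(O)c(O)c(O)c1 | intermediate
6 | allyl 3,4,5-tris(benzyloxy)benzoate | C=CCOC(=O)c1cc(OCc2ccccc2)c(OCc2ccccc2)c(OCc2ccccc2)c1 | intermediate
7 | allyl 3,5-bis(benzyloxy)-4-(dichloroboryloxy)benzoate | C=CCOC(=O)c1cc(OCc2ccccc2)c(OB(Cl)Cl)c(OCc2ccccc2)c1 | intermediate
8 | allyl 3,5-bis(benzyloxy)-4-hydroxybenzoate | C=CCOC(=O)c1cc(OCc2ccccc2)c(O)c(OCc2ccccc2)c1 | intermediate
9 | 3,4,5-tris(benzyloxy)benzoic acid | O=C(O)c1cc(OCc2ccccc2)c(OCc2ccccc2)c(OCc2ccccc2)c1 | starting material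
10 | 3,4,5-tris(benzyloxy)benzoyl chloride | O=C(Cl)c1cc(OCc2ccccc2)c(OCc2ccccc2)c(OCc2ccccc2)c1 | intermediate
11 | allyl 3,5-bis(benzyloxy)-4-[3,4,5-tris(benzyloxy)benzoyloxy]benzoate | C=CCOC(=O)c1cc(OCc2ccccc2)c(OC(=O)c2cc(OCc3ccccc3)c(OCc3ccccc3)c(OCc3ccccc3)c2)c(OCc2ccccc2)c1 | intermediate
12 | 3,5-bis(benzyloxy)-4-[3,4,5-tris(benzyloxy)benzoyloxy]benzoic acid | O=C(O)c1cc(OCc2ccccc2)c(OC(=O)c2cc(OCc3ccccc3)c(OCc3ccccc3)c(OCc3ccccc3)c2)c(OCc2ccccc2)c1 | intermediate
13 | benzyl (3R,4S,5R)-5-O-{3,5-bis(benzyloxy)-4-[3,4,5-tris(benzyloxy)benzoyloxy]benzoyl}-3,4-O-isopropylideneshikimate | O=C(OCc1ccccc1)C1=C[C@H]2OC(C)(C)O[C@H]2[C@H](OC(=O)c2cc(OCc3ccccc3)c(OC(=O)c3cc(OCc4ccccc4)c(OCc4ccccc4)c(OCc4ccccc4)c3)c(OCc3ccccc3)c2)C1 | intermediate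
14 | benzyl 5-O-{3,5-bis(benzyloxy)-4-[3,4,5-tris(benzyloxy)benzoyloxy]benzoyl}shikimate (free cis-3,4-diol; shikimate geometry unchanged, descriptors 3R,4R,5R because the priority order at C4 changes) | O=C(OCc1ccccc1)C1=C[C@@H](O)[C@@H](O)[C@H](OC(=O)c2cc(OCc3ccccc3)c(OC(=O)c3cc(OCc4ccccc4)c(OCc4ccccc4)c(OCc4ccccc4)c3)c(OCc3ccccc3)c2)C1 | intermediate
15 | 3,4-bis-O-(dimethylsulfonio) derivative of 14, bis(trifluoroacetate) (3R,4S,5R, geometry unchanged) | O=C(OCc1ccccc1)C1=C[C@@H](O[S+](C)C)[C@@H](O[S+](C)C)[C@H](OC(=O)c2cc(OCc3ccccc3)c(OC(=O)c3cc(OCc4ccccc4)c(OCc4ccccc4)c(OCc4ccccc4)c3)c(OCc3ccccc3)c2)C1.[O-]C(=O)C(F)(F)F.[O-]C(=O)C(F)(F)F | intermediate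
16 | benzyl (5R)-5-{3,5-bis(benzyloxy)-4-[3,4,5-tris(benzyloxy)benzoyloxy]benzoyloxy}-3,4-dioxocyclohex-1-ene-1-carboxylate | O=C(OCc1ccccc1)C1=CC(=O)C(=O)[C@H](OC(=O)c2cc(OCc3ccccc3)c(OC(=O)c3cc(OCc4ccccc4)c(OCc4ccccc4)c(OCc4ccccc4)c3)c(OCc3ccccc3)c2)C1 | intermediate
17 | benzyl 5-{3,5-bis(benzyloxy)-4-[3,4,5-tris(benzyloxy)benzoyloxy]benzoyloxy}-4-hydroxy-3-oxocyclohexa-1,4-diene-1-carboxylate | O=C(OCc1ccccc1)C1=CC(=O)C(O)=C(OC(=O)c2cc(OCc3ccccc3)c(OC(=O)c3cc(OCc4ccccc4)c(OCc4ccccc4)c(OCc4ccccc4)c3)c(OCc3ccccc3)c2)C1 | intermediate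
18 | benzyl 3,4-dihydroxy-5-{3,5-bis(benzyloxy)-4-[3,4,5-tris(benzyloxy)benzoyloxy]benzoyloxy}benzoate | O=C(OCc1ccccc1)c1cc(O)c(O)c(OC(=O)c2cc(OCc3ccccc3)c(OC(=O)c3cc(OCc4ccccc4)c(OCc4ccccc4)c(OCc4ccccc4)c3)c(OCc3ccccc3)c2)c1 | intermediate
19 | 3,4-dihydroxy-5-{3,5-dihydroxy-4-[(3,4,5-trihydroxybenzoyl)oxy]benzoyloxy}benzoic acid (CNP0317472.0, achiral) | O=C(O)c1cc(O)c(O)c(OC(=O)c2cc(O)c(OC(=O)c3cc(O)c(O)c(O)c3)c(O)c2)c1 | target

Total step count: 12
Longest linear sequence: 9 steps (4 → 5 → 6 → 8 → 11 → 12 → 13 → 14 → 18 → 19, i.e. steps 3, 4, 5, 7, 8, 9, 10, 11, 12)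

Steps most likely to fail

1. Step 11.
- Risk: expulsion of the C5 carboxylate by E1cB may outpace the second oxidation or the C5 enolization. The fresh catechol may also be over-oxidized or methylthiomethylated by surplus activated DMSO.
- Fallback (known chemistry, sets out from 4 and 12, returns at 19): ring A is taken from the aromatic pool instead of being aromatized. Gallic acid 4 is alkylated on the carboxylate only (BnBr, KHCO3, DMF) to give benzyl gallate F1. Dichlorodiphenylmethane and K2CO3 in MeCN bridge two adjacent phenol oxygens, which by the symmetry of the gallate can only leave one meta hydroxyl free. This gives benzyl 7-hydroxy-2,2-diphenyl-1,3-benzodioxole-5-carboxylate F2. Steglich esterification of that hydroxyl with acid 12 gives the fully protected tridepside ketal F3. Hydrogenolysis (H2, Pd/C, THF) then cleaves the six benzyl groups and the diphenylmethylene ketal in one operation to give 19.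

2. Step 5.
- Risk: cleavage may not stop after one benzyl group, because the boron aryloxide formed first can activate a neighbouring ether from within. Binding of BCl3 to the ester carbonyl may also stall the reaction.
- Fallback (sets out from 5, returns at 8): the free O4–H is secured by a temporary orthogonal group placed by acidity, not by selective cleavage. The most acidic phenol of 5, para to the ester, is mono-alkylated with 4-methoxybenzyl chloride (1 equiv, KHCO3, DMF) to give allyl 3,5-dihydroxy-4-(4-methoxybenzyloxy)benzoate F4. The two meta phenols are benzylated (BnBr, K2CO3, DMF) to give allyl 3,5-bis(benzyloxy)-4-(4-methoxybenzyloxy)benzoate F5. The acid-labile 4-methoxybenzyl ether alone is then removed with TFA and Et3SiH in CH2Cl2 at 0 °C, giving 8.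

3. Step 10.
- Risk: hydrolysis of the ketal may be slow for so lipophilic a substrate. Prolonged warming in acid invites acyl shift from O5 to O4 and gradual loss of benzyl ethers.
- Fallback (sets out from 2 and 12, returns at 14): the cis-diol is masked by a group that is removed by neutral exchange instead of hydrolysis. Benzyl shikimate 2 is condensed with PhB(OH)2 (toluene, azeotropic drying) to give benzyl shikimate 3,4-O-phenylboronate F6. Its free O5–H is esterified with 12 (EDC·HCl, DMAP, CH2Cl2) to give the 5-O-acylated 3,4-O-phenylboronate F7. Stirring with pinacol in CH2Cl2 at rt transfers the boron to the diol scavenger and releases 14.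

Further compounds
F1 | step 11 | benzyl gallate | O=C(OCc1ccccc1)c1cc(O)c(O)c(O)c1
F2 | step 11 | benzyl 7-hydroxy-2,2-diphenyl-1,3-benzodioxole-5-carboxylate | O=C(OCc1ccccc1)c1cc(O)c2OC(c3ccccc3)(c3ccccc3)Oc2c1
F3 | step 11 | benzyl 7-{3,5-bis(benzyloxy)-4-[3,4,5-tris(benzyloxy)benzoyloxy]benzoyloxy}-2,2-diphenyl-1,3-benzodioxole-5-carboxylate | O=C(OCc1ccccc1)c1cc(OC(=O)c2cc(OCc3ccccc3)c(OC(=O)c3cc(OCc4ccccc4)c(OCc4ccccc4)c(OCc4ccccc4)c3)c(OCc3ccccc3)c2)c2OC(c3ccccc3)(c3ccccc3)Oc2c1
F4 | step 5 | allyl 3,5-dihydroxy-4-(4-methoxybenzyloxy)benzoate | C=CCOC(=O)c1cc(O)c(OCc2ccc(OC)cc2)c(O)c1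
F5 | step 5 | allyl 3,5-bis(benzyloxy)-4-(4-methoxybenzyloxy)benzoate | C=CCOC(=O)c1cc(OCc2ccccc2)c(OCc2ccc(OC)cc2)c(OCc2ccccc2)c1
F6 | step 10 | benzyl shikimate 3,4-O-phenylboronate (configuration as in 2, free 5-OH) | O=C(OCc1ccccc1)C1=C[C@H]2OB(c3ccccc3)O[C@H]2[C@H](O)C1
F7 | step 10 | benzyl 5-O-{3,5-bis(benzyloxy)-4-[3,4,5-tris(benzyloxy)benzoyloxy]benzoyl}shikimate 3,4-O-phenylboronate (configuration as in 2) | O=C(OCc1ccccc1)C1=C[C@H]2OB(c3ccccc3)O[C@H]2[C@H](OC(=O)c2cc(OCc3ccccc3)c(OC(=O)c3cc(OCc4ccccc4)c(OCc4ccccc4)c(OCc4ccccc4)c3)c(OCc3ccccc3)c2)C1
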